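**Retrosynthetic overview**
1. The ring enone comes from a tertiary allylic alcohol: the ring C–O bond is made by the [3,3]-sigmatropic shift of an allylic chromate (oxidative 1,3-transposition of a MeLi adduct). The butenolide is attached by Negishi coupling of a homoallylic zinc with 4-bromofuran-2(5H)-one.
2. The (E)-trisubstituted olefin comes from a terminal alkyne (Zr-catalysed carboalumination, then ethylene oxide); the alkyne comes from a γ-lactone (DIBAL, Ohira–Bestmann).
3. The 1,1-disubstituted olefin comes from a B-alkyl Suzuki coupling of a ring vinyl group with the enol triflate of (R)-5-acetyl-γ-butyrolactone; the carbinol centre is bought in (R)-5-oxotetrahydrofuran-2-carboxylic acid.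
4. Ring stereocentres: C5 is bought in (R)-5-methylcyclohex-2-en-1-one; the quaternary C4 is set by two α′-alkylations (two-carbon arm first, MeI second, anti to the C5 methyl).
5. Rings: neither ring is constructed. The carbocycle is bought and its enone is unveiled in step 13; the bought butenolide is attached in step 14.

Assumption: (R)-5-methylcyclohex-2-en-1-one (catalogue compound made from (R)-pulegone) is taken as purchasable; the carbinol carbon made in step 4 is carried as an epimer mixture (no descriptor in the SMILES) because step 13 makes it sp2.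

**Step 1**
Reactants: 1 (R)-5-methylcyclohex-2-en-1-one
Product: 3 (5R,6S)-5-methyl-6-[2-(phenylsulfinyl)ethyl]cyclohex-2-en-1-one, via lithium dienolate 2 (not isolated)
Conditions: LiN(i-Pr)2, THF, −78 °C; phenyl vinyl sulfoxide, −78 → −20 °C; aq. NH4Cl
Reagents that add atoms: phenyl vinyl sulfoxide (C=CS(=O)c1ccccc1)
Why: Kinetic α′-deprotonation gives the cross-conjugated dienolate, which undergoes Michael addition to the vinyl sulfoxide (a vinyl cation equivalent) anti to the C5 methyl; the new C6 centre is transient because it is re-enolised in step 2.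

**Step 2**
Reactants: 3 (5R,6S)-5-methyl-6-[2-(phenylsulfinyl)ethyl]cyclohex-2-en-1-one
Product: 5 (5R,6R)-5,6-dimethyl-6-[2-(phenylsulfinyl)ethyl]cyclohex-2-en-1-one, via lithium enolate 4 (not isolated)
Conditions: LiN(i-Pr)2, THF, −78 °C; MeI, DMPU, −78 → 0 °C
Reagents that add atoms: iodomethane (CI)
Why: Enolate alkylation in which MeI attacks the face anti to the adjacent pseudoaxial C5 methyl, so the new methyl is trans to C5-Me and the two-carbon arm cis; this sets the quaternary centre under control of the bought C5 centre.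

**Step 3**
Reactants: 5 (5R,6R)-5,6-dimethyl-6-[2-(phenylsulfinyl)ethyl]cyclohex-2-en-1-one
Product: 6 (5R,6R)-5,6-dimethyl-6-vinylcyclohex-2-en-1-one
Conditions: toluene, CaCO3, 110 °C
Reagents that add atoms: none
Why: Thermal sulfoxide syn-elimination can only take a hydrogen of the inner CH2 of the arm and so unveils the vinyl group on the quaternary carbon without touching either stereocentre.

**Step 4**
Reactants: 6 (5R,6R)-5,6-dimethyl-6-vinylcyclohex-2-en-1-one
Product: 7 (5R,6R)-1,5,6-trimethyl-6-vinylcyclohex-2-en-1-ol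
Conditions: MeLi, Et2O, −78 °C
Reagents that add atoms: methyllithium ([Li]C)
Why: 1,2-Addition of MeLi to the enone (no α′-hydrogen is left to enolise) installs the future vinylic methyl and masks the ring ketone as a tertiary allylic alcohol that tolerates the later hydride, aluminium and boron reagents; the new carbinol centre is destroyed in step 13.

**Step 5**
Reactants: 8 (R)-5-oxotetrahydrofuran-2-carboxylic acid
Product: 10 (R)-5-acetyldihydrofuran-2(3H)-one, via acid chloride 9 (not isolated)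
Conditions: (COCl)2, cat. DMF, CH2Cl2, 0 °C → rt; then Me2CuLi, Et2O, −78 °C
Reagents that add atoms: lithium dimethylcuprate ([Li+].C[Cu-]C)
Why: Acid chloride formation followed by Gilman ketone synthesis, in which the cuprate acylates only the acid chloride at −78 °C and leaves the lactone and the bought carbinol centre untouched.

**Step 6**
Reactants: 10 (R)-5-acetyldihydrofuran-2(3H)-one
Product: 12 1-[(2R)-5-oxotetrahydrofuran-2-yl]ethenyl trifluoromethanesulfonate, via potassium enolate 11 (not isolated)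
Conditions: KN(SiMe3)2, THF, −78 °C; PhNTf2, −78 → 0 °C
Reagents that add atoms: N-phenylbis(trifluoromethanesulfonimide) (O=S(=O)(N(c1ccccc1)S(=O)(=O)C(F)(F)F)C(F)(F)F)
Why: Kinetic deprotonation occurs at the methyl group and not at the hindered oxygen-bearing CH (so the stereocentre is not epimerised), and O-sulfonylation of the enolate gives the terminal enol triflate.

**Step 7**
Reactants: 7 (5R,6R)-1,5,6-trimethyl-6-vinylcyclohex-2-en-1-ol; 12 1-[(2R)-5-oxotetrahydrofuran-2-yl]ethenyl trifluoromethanesulfonate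
Product: 14 (5R)-5-{4-[(1R,6R)-2-hydroxy-1,2,6-trimethylcyclohex-3-en-1-yl]but-1-en-2-yl}dihydrofuran-2(3H)-one, via B-alkyl-9-BBN adduct 13 (not isolated)
Conditions: 7, 9-BBN (2.2 equiv), THF, 0 °C → rt; then 12, PdCl2(dppf) (5 mol %), AsPh3, Cs2CO3, DMF–H2O, rt
Reagents that add atoms: none
Why: B-alkyl Suzuki–Miyaura coupling in which 9-BBN hydroborates only the monosubstituted vinyl group (anti-Markovnikov) and the primary alkylborane couples with the enol triflate to give the 1,1-disubstituted olefin; no stereocentre is involved.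

**Step 8**
Reactants: 14 (5R)-5-{4-[(1R,6R)-2-hydroxy-1,2,6-trimethylcyclohex-3-en-1-yl]but-1-en-2-yl}dihydrofuran-2(3H)-one
Product: 15 (5R)-5-{4-[(1R,6R)-2-hydroxy-1,2,6-trimethylcyclohex-3-en-1-yl]but-1-en-2-yl}tetrahydrofuran-2-ol
Conditions: i-Bu2AlH (2.2 equiv), CH2Cl2, −78 °C
Reagents that add atoms: none
Why: DIBAL reduction of a γ-lactone stops at the lactol at −78 °C because the tetrahedral aluminium alkoxide is stable; the first equivalent is consumed by the tertiary hydroxyl.

**Step 9**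
Reactants: 15 (5R)-5-{4-[(1R,6R)-2-hydroxy-1,2,6-trimethylcyclohex-3-en-1-yl]but-1-en-2-yl}tetrahydrofuran-2-ol
Product: 16 (4R)-1-[(1R,6R)-2-hydroxy-1,2,6-trimethylcyclohex-3-en-1-yl]-3-methylideneoct-7-yn-4-ol
Conditions: dimethyl (1-diazo-2-oxopropyl)phosphonate, K2CO3, MeOH, 0 °C → rt
Reagents that add atoms: dimethyl (1-diazo-2-oxopropyl)phosphonate (COP(=O)(OC)C(=[N+]=[N-])C(C)=O)
Why: Ohira–Bestmann (Seyferth–Gilbert) homologation of the hydroxy aldehyde in equilibrium with the lactol gives the terminal alkyne under mild base and leaves the allylic carbinol centre untouched.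

**Step 10**
Reactants: 16 (4R)-1-[(1R,6R)-2-hydroxy-1,2,6-trimethylcyclohex-3-en-1-yl]-3-methylideneoct-7-yn-4-ol
Product: 18 (3E,7R)-10-[(1R,6R)-2-hydroxy-1,2,6-trimethylcyclohex-3-en-1-yl]-4-methyl-8-methylidenedec-3-ene-1,7-diol, via alkenyldimethylalane 17 (not isolated)
Conditions: AlMe3 (5 equiv), Cp2ZrCl2 (25 mol %), CH2Cl2, 0 °C → rt; then n-BuLi, THF, −78 °C; ethylene oxide, −78 → 0 °C
Reagents that add atoms: trimethylaluminium (C[Al](C)C); ethylene oxide (C1CO1)
Why: Negishi zirconium-catalysed carboalumination adds Me–Al syn across the alkyne with methyl on the internal carbon, and the derived alanate opens ethylene oxide with retention of geometry, giving the (E)-homoallylic alcohol.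

**Step 11**
Reactants: 18 (3E,7R)-10-[(1R,6R)-2-hydroxy-1,2,6-trimethylcyclohex-3-en-1-yl]-4-methyl-8-methylidenedec-3-ene-1,7-diol
Product: 19 (4R,7E)-1-[(1R,6R)-2-hydroxy-1,2,6-trimethylcyclohex-3-en-1-yl]-10-iodo-7-methyl-3-methylidenedec-7-en-4-ol
Conditions: PPh3, I2, imidazole, CH2Cl2, 0 °C
Reagents that add atoms: iodine (II)
Why: Appel-type iodination proceeds by SN2 on the alkoxyphosphonium ion and is selective for the primary alcohol over the hindered secondary allylic and tertiary alcohols.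

**Step 12**
Reactants: 19 (4R,7E)-1-[(1R,6R)-2-hydroxy-1,2,6-trimethylcyclohex-3-en-1-yl]-10-iodo-7-methyl-3-methylidenedec-7-en-4-ol
Product: 20 (4R,7E)-1-[(1R,6R)-2-hydroxy-1,2,6-trimethylcyclohex-3-en-1-yl]-10-iodo-7-methyl-3-methylidenedec-7-en-4-yl acetate
Conditions: Ac2O, pyridine, DMAP (cat.), CH2Cl2, 0 °C → rt
Reagents that add atoms: acetic anhydride (CC(=O)OC(C)=O)
Why: DMAP-catalysed acylation esterifies the secondary allylic alcohol with retention (the C–O bond is not broken), while the tertiary alcohol is too hindered to react.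

**Step 13**
Reactants: 20 (4R,7E)-1-[(1R,6R)-2-hydroxy-1,2,6-trimethylcyclohex-3-en-1-yl]-10-iodo-7-methyl-3-methylidenedec-7-en-4-yl acetate
Product: 23 (4R,7E)-10-iodo-7-methyl-3-methylidene-1-[(1R,6R)-1,2,6-trimethyl-4-oxocyclohex-2-en-1-yl]dec-7-en-4-yl acetate, via tertiary allylic chlorochromate 21 (not isolated), via transposed secondary allylic chlorochromate 22 (not isolated)
Conditions: pyridinium chlorochromate, NaOAc, 4 Å sieves, CH2Cl2, rt
Reagents that add atoms: pyridinium chlorochromate ([O-][Cr](=O)(=O)Cl.c1cc[nH+]cc1)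
Why: Dauben–Babler oxidative transposition: the tertiary allylic chromate ester undergoes a [3,3]-sigmatropic rearrangement that forms the new ring C–O bond, and the resulting secondary chromate is oxidised to the β-methyl enone; the epimeric carbinol carbon becomes sp2 and no other stereocentre is touched.

**Step 14**
Reactants: 23 (4R,7E)-10-iodo-7-methyl-3-methylidene-1-[(1R,6R)-1,2,6-trimethyl-4-oxocyclohex-2-en-1-yl]dec-7-en-4-yl acetate; 24 4-bromofuran-2(5H)-one
Product: 26 (4R,7E)-7-methyl-3-methylidene-10-(5-oxo-2,5-dihydrofuran-3-yl)-1-[(1R,6R)-1,2,6-trimethyl-4-oxocyclohex-2-en-1-yl]dec-7-en-4-yl acetate, via alkylzinc iodide 25 (not isolated)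
Conditions: Zn dust, LiCl, THF, 40 °C; then 24, PdCl2(dppf) (5 mol %), THF–DMA, rt
Reagents that add atoms: none
Why: LiCl-assisted zinc insertion into the primary iodide tolerates enone and acetate, and Negishi cross-coupling with the activated vinyl bromide attaches the bought butenolide with the olefin geometry and all three stereocentres unchanged.

**Compound list**
1 | (R)-5-methylcyclohex-2-en-1-one | O=C1C=CC[C@@H](C)C1 | starting material
2 | lithium (R)-3-methylcyclohexa-1,5-dien-1-olate | [Li+].[O-]C1=C[C@H](C)CC=C1 | intermediate (not isolated)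
3 | (5R,6S)-5-methyl-6-[2-(phenylsulfinyl)ethyl]cyclohex-2-en-1-one (both sulfur epimers) | O=C1C=CC[C@@H](C)[C@@H]1CCS(=O)c1ccccc1 | intermediate
4 | lithium (3R)-3-methyl-2-[2-(phenylsulfinyl)ethyl]cyclohexa-1,5-dien-1-olate | [Li+].[O-]C1=C(CCS(=O)c2ccccc2)[C@H](C)CC=C1 | intermediate (not isolated)
5 | (5R,6R)-5,6-dimethyl-6-[2-(phenylsulfinyl)ethyl]cyclohex-2-en-1-one (both sulfur epimers) | O=C1C=CC[C@@H](C)[C@@]1(C)CCS(=O)c1ccccc1 | intermediate
6 | (5R,6R)-5,6-dimethyl-6-vinylcyclohex-2-en-1-one | O=C1C=CC[C@@H](C)[C@@]1(C)C=C | intermediate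
7 | (5R,6R)-1,5,6-trimethyl-6-vinylcyclohex-2-en-1-ol (C1 epimers) | CC1(O)C=CC[C@@H](C)[C@@]1(C)C=C | intermediate
8 | (R)-5-oxotetrahydrofuran-2-carboxylic acid | OC(=O)[C@H]1CCC(=O)O1 | starting material
9 | (R)-5-oxotetrahydrofuran-2-carbonyl chloride | ClC(=O)[C@H]1CCC(=O)O1 | intermediate (not isolated)
10 | (R)-5-acetyldihydrofuran-2(3H)-one | CC(=O)[C@H]1CCC(=O)O1 | intermediate
11 | potassium 1-[(2R)-5-oxotetrahydrofuran-2-yl]ethen-1-olate | [K+].[O-]C(=C)[C@H]1CCC(=O)O1 | intermediate (not isolated)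
12 | 1-[(2R)-5-oxotetrahydrofuran-2-yl]ethenyl trifluoromethanesulfonate | C=C(OS(=O)(=O)C(F)(F)F)[C@H]1CCC(=O)O1 | intermediate
13 | 9-{2-[(1R,6R)-2-hydroxy-1,2,6-trimethylcyclohex-3-en-1-yl]ethyl}-9-borabicyclo[3.3.1]nonane | CC1(O)C=CC[C@@H](C)[C@@]1(C)CCB1C2CCCC1CCC2 | intermediate (not isolated)
14 | (5R)-5-{4-[(1R,6R)-2-hydroxy-1,2,6-trimethylcyclohex-3-en-1-yl]but-1-en-2-yl}dihydrofuran-2(3H)-one | CC1(O)C=CC[C@@H](C)[C@@]1(C)CCC(=C)[C@H]1CCC(=O)O1 | intermediate
15 | (5R)-5-{4-[(1R,6R)-2-hydroxy-1,2,6-trimethylcyclohex-3-en-1-yl]but-1-en-2-yl}tetrahydrofuran-2-ol (anomers) | CC1(O)C=CC[C@@H](C)[C@@]1(C)CCC(=C)[C@H]1CCC(O)O1 | intermediate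
16 | (4R)-1-[(1R,6R)-2-hydroxy-1,2,6-trimethylcyclohex-3-en-1-yl]-3-methylideneoct-7-yn-4-ol | CC1(O)C=CC[C@@H](C)[C@@]1(C)CCC(=C)[C@H](O)CCC#C | intermediate
17 | (E)-alkenyldimethylalane from 16 (both hydroxyls as dimethylaluminium alkoxides) | CC1(O[Al](C)C)C=CC[C@@H](C)[C@@]1(C)CCC(=C)[C@H](O[Al](C)C)CC/C(C)=C/[Al](C)C | intermediate (not isolated)
18 | (3E,7R)-10-[(1R,6R)-2-hydroxy-1,2,6-trimethylcyclohex-3-en-1-yl]-4-methyl-8-methylidenedec-3-ene-1,7-diol | CC1(O)C=CC[C@@H](C)[C@@]1(C)CCC(=C)[C@H](O)CC/C(C)=C/CCO | intermediate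
19 | (4R,7E)-1-[(1R,6R)-2-hydroxy-1,2,6-trimethylcyclohex-3-en-1-yl]-10-iodo-7-methyl-3-methylidenedec-7-en-4-ol | CC1(O)C=CC[C@@H](C)[C@@]1(C)CCC(=C)[C@H](O)CC/C(C)=C/CCI | intermediate
20 | (4R,7E)-1-[(1R,6R)-2-hydroxy-1,2,6-trimethylcyclohex-3-en-1-yl]-10-iodo-7-methyl-3-methylidenedec-7-en-4-yl acetate | CC1(O)C=CC[C@@H](C)[C@@]1(C)CCC(=C)[C@H](OC(C)=O)CC/C(C)=C/CCI | intermediate
21 | tertiary allylic chlorochromate ester of 20 | CC1(O[Cr](=O)(=O)Cl)C=CC[C@@H](C)[C@@]1(C)CCC(=C)[C@H](OC(C)=O)CC/C(C)=C/CCI | intermediate (not isolated)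
22 | transposed secondary allylic chlorochromate ester (chromate on the future carbonyl carbon) | CC1=CC(O[Cr](=O)(=O)Cl)C[C@@H](C)[C@@]1(C)CCC(=C)[C@H](OC(C)=O)CC/C(C)=C/CCI | intermediate (not isolated)
23 | (4R,7E)-10-iodo-7-methyl-3-methylidene-1-[(1R,6R)-1,2,6-trimethyl-4-oxocyclohex-2-en-1-yl]dec-7-en-4-yl acetate | CC1=CC(=O)C[C@@H](C)[C@@]1(C)CCC(=C)[C@H](OC(C)=O)CC/C(C)=C/CCI | intermediate
24 | 4-bromofuran-2(5H)-one | O=C1C=C(Br)CO1 | starting material
25 | alkylzinc iodide from 23 | CC1=CC(=O)C[C@@H](C)[C@@]1(C)CCC(=C)[C@H](OC(C)=O)CC/C(C)=C/CC[Zn]I | intermediate (not isolated)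
26 | CNP0204194.1, (4R,7E)-7-methyl-3-methylidene-10-(5-oxo-2,5-dihydrofuran-3-yl)-1-[(1R,6R)-1,2,6-trimethyl-4-oxocyclohex-2-en-1-yl]dec-7-en-4-yl acetate | C=C(CC[C@@]1(C)C(C)=CC(=O)C[C@H]1C)[C@@H](CC/C(C)=C/CCC1=CC(=O)OC1)OC(C)=O | target

**Totals**
Total step count: 14 (four on the ring branch, two on the lactone branch, eight after their union).
Longest linear sequence: 12 steps (1, 2, 3, 4, then 7 to 14).

**Three steps most likely to fail**

Step 1. The α-sulfinyl carbanion formed in the Michael addition can be quenched by product, and the resulting enolate can add a second vinyl sulfoxide. The fallback sets out from 1 and comes back at 6. Dienolate 2 is alkylated with allyl bromide to give (5R,6S)-6-allyl-5-methylcyclohex-2-en-1-one F1. Re-enolisation with LiN(i-Pr)2 gives lithium (3R)-2-allyl-3-methylcyclohexa-1,5-dien-1-olate F2, and MeI (anti to the C5 methyl) gives (5R,6R)-6-allyl-5,6-dimethylcyclohex-2-en-1-one F3. RuHCl(CO)(PPh3)3 in toluene at 80 °C moves the terminal olefin into conjugation-free internal position to give (5R,6S)-5,6-dimethyl-6-[(E)-prop-1-en-1-yl]cyclohex-2-en-1-one F4. Ethenolysis under ethylene with the second-generation Hoveyda–Grubbs catalyst cuts off one carbon and delivers 6.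

Step 10. The one-pot carboalumination and epoxide opening runs on a substrate with two free hydroxyls; the tertiary allylic aluminium alkoxide may ionise and the alanate may open ethylene oxide poorly. The fallback sets out from 16 and comes back at 18. The alkenylalane 17 is quenched with I2 to give (4R,7E)-1-[(1R,6R)-2-hydroxy-1,2,6-trimethylcyclohex-3-en-1-yl]-8-iodo-7-methyl-3-methylideneoct-7-en-4-ol F5. Separately, tert-butyldimethyl(vinyloxy)silane is hydroborated with 9-BBN to 9-[2-(tert-butyldimethylsilyloxy)ethyl]-9-borabicyclo[3.3.1]nonane F6. B-alkyl Suzuki coupling of F5 with F6 (PdCl2(dppf), AsPh3, Cs2CO3) gives the 1-O-tert-butyldimethylsilyl ether of 18 F7, and Bu4NF returns 18.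

Step 14. Zerovalent palladium can ionise the allylic acetate of 23 or of the product while the Negishi coupling runs. The fallback sets out from 19 and comes back at 26, carrying the carbinol as a silyl ether through oxidation and coupling and acetylating last. TBSCl and imidazole give the secondary tert-butyldimethylsilyl ether of 19 F8. Pyridinium chlorochromate converts it through its tertiary allylic chlorochromate F9 and the transposed secondary allylic chlorochromate F10 into the silyl-protected iodo enone F11. Zinc insertion gives the alkylzinc iodide F12, and coupling with 24 gives the silyl-protected butenolide F13. HF·pyridine frees the deacetyl alcohol F14, and Ac2O, pyridine and DMAP give 26.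

**Further compounds**
F1 | step 1 | (5R,6S)-6-allyl-5-methylcyclohex-2-en-1-one | O=C1C=CC[C@@H](C)[C@@H]1CC=C
F2 | step 1 | lithium (3R)-2-allyl-3-methylcyclohexa-1,5-dien-1-olate | [Li+].[O-]C1=C(CC=C)[C@H](C)CC=C1
F3 | step 1 | (5R,6R)-6-allyl-5,6-dimethylcyclohex-2-en-1-one | O=C1C=CC[C@@H](C)[C@@]1(C)CC=C
F4 | step 1 | (5R,6S)-5,6-dimethyl-6-[(E)-prop-1-en-1-yl]cyclohex-2-en-1-one | O=C1C=CC[C@@H](C)[C@@]1(C)/C=C/C
F5 | step 10 | (4R,7E)-1-[(1R,6R)-2-hydroxy-1,2,6-trimethylcyclohex-3-en-1-yl]-8-iodo-7-methyl-3-methylideneoct-7-en-4-ol | CC1(O)C=CC[C@@H](C)[C@@]1(C)CCC(=C)[C@H](O)CC/C(C)=C/I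
F6 | step 10 | 9-[2-(tert-butyldimethylsilyloxy)ethyl]-9-borabicyclo[3.3.1]nonane | CC(C)(C)[Si](C)(C)OCCB1C2CCCC1CCC2
F7 | step 10 | 1-O-tert-butyldimethylsilyl ether of 18 | CC1(O)C=CC[C@@H](C)[C@@]1(C)CCC(=C)[C@H](O)CC/C(C)=C/CCO[Si](C)(C)C(C)(C)C
F8 | step 14 | secondary tert-butyldimethylsilyl ether of 19 | CC1(O)C=CC[C@@H](C)[C@@]1(C)CCC(=C)[C@H](O[Si](C)(C)C(C)(C)C)CC/C(C)=C/CCI
F9 | step 14 | tertiary allylic chlorochromate ester of F8 | CC1(O[Cr](=O)(=O)Cl)C=CC[C@@H](C)[C@@]1(C)CCC(=C)[C@H](O[Si](C)(C)C(C)(C)C)CC/C(C)=C/CCI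
F10 | step 14 | transposed secondary allylic chlorochromate ester from F9 | CC1=CC(O[Cr](=O)(=O)Cl)C[C@@H](C)[C@@]1(C)CCC(=C)[C@H](O[Si](C)(C)C(C)(C)C)CC/C(C)=C/CCI
F11 | step 14 | tert-butyldimethylsilyl ether analogue of 23 (silyl-protected iodo enone) | CC1=CC(=O)C[C@@H](C)[C@@]1(C)CCC(=C)[C@H](O[Si](C)(C)C(C)(C)C)CC/C(C)=C/CCI
F12 | step 14 | alkylzinc iodide from F11 | CC1=CC(=O)C[C@@H](C)[C@@]1(C)CCC(=C)[C@H](O[Si](C)(C)C(C)(C)C)CC/C(C)=C/CC[Zn]I
F13 | step 14 | tert-butyldimethylsilyl ether of deacetyl 26 | CC1=CC(=O)C[C@@H](C)[C@@]1(C)CCC(=C)[C@H](O[Si](C)(C)C(C)(C)C)CC/C(C)=C/CCC1=CC(=O)OC1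
F14 | step 14 | deacetyl 26 (free secondary alcohol) | CC1=CC(=O)C[C@@H](C)[C@@]1(C)CCC(=C)[C@H](O)CC/C(C)=C/CCC1=CC(=O)OC1
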